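**Plan**

1. Target numbering: C1 = CMe2, C2 and C4 = CHCl, C3 = alkylidene carbon, C6 = CHBr, C1′/C2′ = side chain. The cuts, in order: C4–Cl together with the C3=C1′ bond (allylic 1,3-transposition from a C1′ carbinol); C2–Cl (1,3-transposition from a C4 alcohol); C3–C1′ (Stille coupling); then the ring bonds C2–C3 and C3–C4, with C3 excised as a carbene carbon. This leaves (S)-4-bromo-3,3-dimethylcyclopentene.
2. Enabling feature: C2–C3–C4 is an allyl unit (CHX–C(sp2)–CHX) inside the six-membered ring. An allyl cation over these three atoms is the ring-opened form of a cyclopropyl cation. A C2–C4 bond is therefore made on purpose in a 6,6-dibromobicyclo[3.1.0]hexane and broken again, which turns the cyclopentane into the cyclohexane and inserts C3 with a vinyl bromide handle.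
3. Forward order: commercial cyclopentanedione → cyclopentenol → bromide → bicyclo[3.1.0]hexane → cyclohexene ring (step 6) → acyl side chain on C3 → chlorine moved from C4–O to C2 → side-chain carbinol → chlorine delivered to C4 as the double bond leaves the ring.
4. Stereochemistry: C6–Br from a CBS desymmetrisation followed by Appel inversion. C2–Cl by syn transfer from the C4 carbinol formed in the ring expansion. C4–Cl and the Z alkene together from a CBS-set side-chain carbinol through a chair-like SNi′ transition state.

Key step: step 6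

Remark: dibromocarbene may add to either face of 7; both adducts give the same allyl cation in step 6, so only the anti adduct is drawn as 8.

**Step 1**
Reactants: 1 2,2-dimethylcyclopentane-1,3-dione
Product: 2 (3R)-3-hydroxy-2,2-dimethylcyclopentan-1-one
Conditions: (S)-2-methyl-CBS-oxazaborolidine (0.2 equiv), BH3·SMe2 (0.6 equiv), THF, −30 °C; MeOH quench
Reagents that add atoms: none
Why: Corey–Bakshi–Shibata reduction of one of the two homotopic carbonyl groups (desymmetrisation); with the quaternary carbon as the large group the (S)-catalyst should give the (R)-carbinol, which is the stereochemical source of the C–Br centre.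

**Step 2**
Reactants: 2 (3R)-3-hydroxy-2,2-dimethylcyclopentan-1-one
Product: 3 N′-[(1E,3R)-3-hydroxy-2,2-dimethylcyclopentylidene]-2,4,6-tri(propan-2-yl)benzenesulfonohydrazide
Conditions: 2,4,6-triisopropylbenzenesulfonyl hydrazide, cat. HCl, THF, rt
Reagents that add atoms: 2,4,6-tri(propan-2-yl)benzenesulfonohydrazide (NNS(=O)(=O)c1c(C(C)C)cc(C(C)C)cc1C(C)C)
Why: Acid-catalysed condensation of the hindered ketone with the arenesulfonyl hydrazide; the triisopropylphenyl group avoids ortho-lithiation in the next step.

**Step 3**
Reactants: 3 N′-[(1E,3R)-3-hydroxy-2,2-dimethylcyclopentylidene]-2,4,6-tri(propan-2-yl)benzenesulfonohydrazide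
Product: 5 (1R)-2,2-dimethylcyclopent-3-en-1-ol, via dilithiated cyclopentenolate 4 (not isolated)
Conditions: n-BuLi (3.3 equiv), THF–TMEDA, −78 to 0 °C; then H2O
Reagents that add atoms: none
Why: Shapiro reaction: after deprotonation of OH and NH the third equivalent removes the only available α-hydrogen (the other α-carbon is quaternary), loss of sulfinate and N2 gives the vinyllithium, and water protonates it to the alkene without touching the carbinol centre.

**Step 4**
Reactants: 5 (1R)-2,2-dimethylcyclopent-3-en-1-ol
Product: 7 (4S)-4-bromo-3,3-dimethylcyclopent-1-ene, via alkoxyphosphonium bromide 6 (not isolated)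
Conditions: CBr4, PPh3, CH2Cl2, 0 °C to reflux
Reagents that add atoms: tetrabromomethane (BrC(Br)(Br)Br)
Why: Appel reaction: bromide displaces the alkoxyphosphonium group by SN2 with inversion, turning the (R)-alcohol into the (S)-bromide; a cyclopentane tolerates backside attack next to a quaternary carbon better than a cyclohexane would.

**Step 5**
Reactants: 7 (4S)-4-bromo-3,3-dimethylcyclopent-1-ene
Product: 8 (1S,3S,5S)-3,6,6-tribromo-2,2-dimethylbicyclo[3.1.0]hexane (cyclopropane anti to the C3 bromine)
Conditions: CHBr3, 50% aq NaOH, BnEt3NCl (cat.), CH2Cl2, 0 °C to rt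
Reagents that add atoms: bromoform (BrC(Br)Br)
Why: [2+1] cycloaddition of dibromocarbene generated under phase-transfer conditions (mild enough that the secondary bromide should survive), stereospecifically cis on the alkene and expected anti to the ring bromine.

**Step 6**
Reactants: 8 (1S,3S,5S)-3,6,6-tribromo-2,2-dimethylbicyclo[3.1.0]hexane
Product: 10 (1S,5S)-2,5-dibromo-4,4-dimethylcyclohex-2-en-1-ol (OH trans to the C5 bromine), via 2-bromoallyl cation 9 (not isolated)
Conditions: AgNO3 (1.5 equiv), acetone–H2O (4:1), rt, dark
Reagents that add atoms: water (O)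
Why: Ag+ abstracts the endo bromide of the CBr2 group while the C1–C5 bond opens in a concerted, thermally allowed disrotatory two-electron electrocyclic ring opening (cyclopropyl to allyl cation), which turns the five-membered ring of 8 into the six-membered cation 9; water then adds to an allyl terminus and loses a proton. The closest known reaction type is the silver-promoted solvolytic ring expansion of ring-fused gem-dihalocyclopropanes to 2-halocycloalk-2-enols. No ring is closed: the six-membered ring arises by cleavage of the zero-atom bridge of the bicyclo[3.1.0]hexane, so the carbene carbon becomes the ring member between the two former olefinic carbons. The only new stereocentre is the carbinol carbon, set by substrate control: water should add pseudoaxially to the half-chair cation on the face that keeps the bromine of the remote CHBr carbon pseudoequatorial, that is trans to this bromine. The step needs regioselectivity between the two allyl termini, which the neopentyl shielding of the terminus next to CMe2 should secure, and chemoselectivity for the cyclopropyl C–Br over the secondary alkyl C–Br, which rests on the assistance of the opening sigma bond. Both face isomers of 8 give the same cation.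

**Step 7**
Reactants: 10 (1S,5S)-2,5-dibromo-4,4-dimethylcyclohex-2-en-1-ol
Product: 11 (1S,5S)-5-bromo-2-(1-ethoxyethenyl)-4,4-dimethylcyclohex-2-en-1-ol
Conditions: tributyl(1-ethoxyvinyl)stannane (1.3 equiv), Pd(PPh3)4 (5 mol %), toluene, 90 °C
Reagents that add atoms: tributyl(1-ethoxyethenyl)stannane (CCCC[Sn](CCCC)(CCCC)C(=C)OCC)
Why: Stille coupling: zerovalent palladium should insert into the vinyl C–Br bond only (the neopentyl secondary C–Br bond and the free hydroxyl are inert), and the stannane delivers a masked acetyl group to the ring carbon that came from the carbene.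

**Step 8**
Reactants: 11 (1S,5S)-5-bromo-2-(1-ethoxyethenyl)-4,4-dimethylcyclohex-2-en-1-ol
Product: 13 2-bromo-1-[(4S,6S)-4-bromo-6-hydroxy-3,3-dimethylcyclohex-1-en-1-yl]ethan-1-one, via bromo oxocarbenium ion 12 (not isolated)
Conditions: NBS (1.05 equiv), THF–H2O (4:1), 0 °C; product used directly
Reagents that add atoms: N-bromosuccinimide (O=C1CCC(=O)N1Br); water (O)
Why: Electrophilic bromination of the enol ether at its terminal carbon, capture of the oxocarbenium ion by water and loss of ethanol give the bromomethyl ketone (the standard unmasking of a 1-ethoxyvinyl group); the enol ether should outcompete the ring alkene for NBS.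

**Step 9**
Reactants: 13 2-bromo-1-[(4S,6S)-4-bromo-6-hydroxy-3,3-dimethylcyclohex-1-en-1-yl]ethan-1-one
Product: 15 2-bromo-1-[(4S,6S)-4-bromo-6-chloro-5,5-dimethylcyclohex-1-en-1-yl]ethan-1-one, via allylic chlorosulfite 14 (not isolated)
Conditions: SOCl2 (1.2 equiv), Et2O, −20 to 0 °C, no base
Reagents that add atoms: thionyl chloride (O=S(Cl)Cl)
Why: SNi′ reaction of a Morita–Baylis–Hillman-type alcohol: the chlorosulfite should deliver chloride, on the face it occupies, to the enone β-carbon (the olefinic CH next to CMe2) while the double bond moves to the former carbinol carbon, so the new C–Cl centre copies the carbinol configuration and ends trans to the ring bromine, the sense also preferred for pseudoaxial delivery.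

**Step 10**
Reactants: 15 2-bromo-1-[(4S,6S)-4-bromo-6-chloro-5,5-dimethylcyclohex-1-en-1-yl]ethan-1-one
Product: 16 (1S)-2-bromo-1-[(4S,6S)-4-bromo-6-chloro-5,5-dimethylcyclohex-1-en-1-yl]ethan-1-ol
Conditions: (S)-2-methyl-CBS-oxazaborolidine (0.2 equiv), BH3·SMe2 (0.7 equiv), THF, −30 °C; MeOH quench
Reagents that add atoms: none
Why: Corey–Bakshi–Shibata reduction: reagent-controlled 1,2-hydride delivery, with the substituted cyclohexenyl group as the large and CH2Br as the small substituent, should give the (1S)-bromohydrin without touching the allylic chloride or the C–Br bonds.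

**Step 11**
Reactants: 16 (1S)-2-bromo-1-[(4S,6S)-4-bromo-6-chloro-5,5-dimethylcyclohex-1-en-1-yl]ethan-1-ol
Product: 18 (2S,4S,6S)-6-bromo-3-[(Z)-2-bromoethylidene]-2,4-dichloro-1,1-dimethylcyclohexane, via allylic chlorosulfite 17 (not isolated)
Conditions: SOCl2 (1.2 equiv), Et2O, 0 °C to rt, no base
Reagents that add atoms: thionyl chloride (O=S(Cl)Cl)
Why: SNi′ reaction of a secondary allylic alcohol with SOCl2 in ether: chlorosulfite 17 should collapse through a six-membered chair-like transition state with CH2Br pseudoequatorial, so chloride arrives at the ring olefinic carbon on the face fixed by the (1S)-carbinol (cis to the ring chlorine, trans to bromine) and CH2Br ends trans to the new CHCl carbon, which is the Z geometry of 18; direct substitution is retarded by the adjacent CH2Br group.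

**Compound list**

1 | 2,2-dimethylcyclopentane-1,3-dione | CC1(C)C(=O)CCC1=O | starting material
2 | (3R)-3-hydroxy-2,2-dimethylcyclopentan-1-one | CC1(C)[C@H](O)CCC1=O | intermediate
3 | N′-[(1E,3R)-3-hydroxy-2,2-dimethylcyclopentylidene]-2,4,6-tri(propan-2-yl)benzenesulfonohydrazide | CC1(C)[C@H](O)CC/C1=N\NS(=O)(=O)c2c(C(C)C)cc(C(C)C)cc2C(C)C | intermediate
4 | lithium (1R)-3-lithio-2,2-dimethylcyclopent-3-en-1-olate | CC1(C)[C@H](O[Li])CC=C1[Li] | intermediate
5 | (1R)-2,2-dimethylcyclopent-3-en-1-ol | CC1(C)[C@H](O)CC=C1 | intermediate
6 | [(1R)-2,2-dimethylcyclopent-3-en-1-yl]oxy(triphenyl)phosphonium bromide | CC1(C)[C@H](O[P+](c2ccccc2)(c2ccccc2)c2ccccc2)CC=C1.[Br-] | intermediate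
7 | (4S)-4-bromo-3,3-dimethylcyclopent-1-ene | CC1(C)[C@@H](Br)CC=C1 | intermediate
8 | (1S,3S,5S)-3,6,6-tribromo-2,2-dimethylbicyclo[3.1.0]hexane | CC1(C)[C@@H](Br)C[C@@H]2C(Br)(Br)[C@H]12 | intermediate
9 | (5S)-2,5-dibromo-4,4-dimethylcyclohex-2-en-1-ylium | CC1(C)[C@@H](Br)C[CH+]C(Br)=C1 | intermediate
10 | (1S,5S)-2,5-dibromo-4,4-dimethylcyclohex-2-en-1-ol | CC1(C)[C@@H](Br)C[C@H](O)C(Br)=C1 | intermediate
11 | (1S,5S)-5-bromo-2-(1-ethoxyethenyl)-4,4-dimethylcyclohex-2-en-1-ol | CC1(C)[C@@H](Br)C[C@H](O)C(C(=C)OCC)=C1 | intermediate
12 | {2-bromo-1-[(4S,6S)-4-bromo-6-hydroxy-3,3-dimethylcyclohex-1-en-1-yl]ethylidene}(ethyl)oxidanium | CC1(C)[C@@H](Br)C[C@H](O)C(C(CBr)=[O+]CC)=C1 | intermediate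
13 | 2-bromo-1-[(4S,6S)-4-bromo-6-hydroxy-3,3-dimethylcyclohex-1-en-1-yl]ethan-1-one | CC1(C)[C@@H](Br)C[C@H](O)C(C(=O)CBr)=C1 | intermediate
14 | (1S,5S)-5-bromo-2-(bromoacetyl)-4,4-dimethylcyclohex-2-en-1-yl chlorosulfite (sulfur epimers) | CC1(C)[C@@H](Br)C[C@H](OS(=O)Cl)C(C(=O)CBr)=C1 | intermediate
15 | 2-bromo-1-[(4S,6S)-4-bromo-6-chloro-5,5-dimethylcyclohex-1-en-1-yl]ethan-1-one | CC1(C)[C@@H](Br)CC=C(C(=O)CBr)[C@@H]1Cl | intermediate
16 | (1S)-2-bromo-1-[(4S,6S)-4-bromo-6-chloro-5,5-dimethylcyclohex-1-en-1-yl]ethan-1-ol | CC1(C)[C@@H](Br)CC=C([C@H](O)CBr)[C@@H]1Cl | intermediate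
17 | (1S)-2-bromo-1-[(4S,6S)-4-bromo-6-chloro-5,5-dimethylcyclohex-1-en-1-yl]ethyl chlorosulfite (sulfur epimers) | CC1(C)[C@@H](Br)CC=C([C@H](OS(=O)Cl)CBr)[C@@H]1Cl | intermediate
18 | (2S,4S,6S)-6-bromo-3-[(Z)-2-bromoethylidene]-2,4-dichloro-1,1-dimethylcyclohexane | CC1(C)[C@@H](Br)C[C@H](Cl)/C(=C/CBr)[C@@H]1Cl | target

**Step count and risks**

Total steps: 11. Longest linear sequence: 11 steps (fully linear from 1).

Step 11. What may go wrong: the syn SNi′ pathway may leak into a solvent-separated ion pair or into direct substitution at the carbinol carbon, eroding facial selectivity at the new C–Cl carbon and the olefin geometry. The required transition state also places the departing oxygen on the same face as the pseudoaxial ring chlorine, which may slow it relative to these leaks. The fallback sets out from 15 and returns to 18. Reduction of 15 with the enantiomeric (R)-2-methyl-CBS-oxazaborolidine and BH3·SMe2 should give the epimeric (1R)-bromohydrin F1. K2CO3 in MeOH should close it to the vinyl oxirane F2. 1,4-Addition of HCl (Et2O, −78 °C) to the vinyl oxirane, anti to the C–O bond that now lies on the face away from the ring chlorine, should give the Z allylic alcohol F3. An Appel reaction (CBr4, PPh3, CH2Cl2, 0 °C) on the primary allylic alcohol then gives 18.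

Step 9. What may go wrong: substitution without allylic shift, loss of the syn course, or chloride-mediated SN2′ re-equilibration of the labile allylic chloride between the two ring positions. The fallback sets out from 13 and returns to 15. Acetylation without amine base (Ac2O, cat. Sc(OTf)3, MeCN, 0 °C) gives the acetate F4. TiCl4 in CH2Cl2 at −78 °C then effects a stepwise conjugate addition–elimination of chloride. In this mode the carbinol configuration no longer matters, and chloride should add pseudoaxially to the β-carbon, trans to the ring bromine.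

Step 6. What may go wrong: poor facial selectivity in the capture of cation 9 by water (if bromine prefers the pseudoaxial position in the cation), and partial capture at the hindered terminus. The fallback sets out from 8 and returns to 10. The silver-promoted opening is run as before and the carbinol epimer F5 is not separated from 10. Oxidation of the mixture with MnO2 in CH2Cl2 gives the 2-bromoenone F6 (kept free of base because of the β-bromine). Reduction with (R)-2-methyl-CBS-oxazaborolidine and BH3·SMe2 sets the carbinol under reagent control and gives 10 as one diastereomer.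

**Further compounds**

F1 | step 11 | (1R)-2-bromo-1-[(4S,6S)-4-bromo-6-chloro-5,5-dimethylcyclohex-1-en-1-yl]ethan-1-ol | CC1(C)[C@@H](Br)CC=C([C@@H](O)CBr)[C@@H]1Cl
F2 | step 11 | (2R)-2-[(4S,6S)-4-bromo-6-chloro-5,5-dimethylcyclohex-1-en-1-yl]oxirane | CC1(C)[C@@H](Br)CC=C([C@@H]2CO2)[C@@H]1Cl
F3 | step 11 | (2Z)-2-[(2S,4S,6S)-4-bromo-2,6-dichloro-3,3-dimethylcyclohexylidene]ethan-1-ol | CC1(C)[C@@H](Br)C[C@H](Cl)/C(=C/CO)[C@@H]1Cl
F4 | step 9 | (1S,5S)-5-bromo-2-(bromoacetyl)-4,4-dimethylcyclohex-2-en-1-yl acetate | CC1(C)[C@@H](Br)C[C@H](OC(C)=O)C(C(=O)CBr)=C1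
F5 | step 6 | (1R,5S)-2,5-dibromo-4,4-dimethylcyclohex-2-en-1-ol | CC1(C)[C@@H](Br)C[C@@H](O)C(Br)=C1
F6 | step 6 | (5S)-2,5-dibromo-4,4-dimethylcyclohex-2-en-1-one | CC1(C)[C@@H](Br)CC(=O)C(Br)=C1
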